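The target forms from the intermediate in a catalysed step, in competition with the intermediate's first-order loss to side product, and I compared three flasks differing in temperature.

in all of them: solid substrate 1.0 M; reagent 2.00 M; catalyst 150 mM; time 2.0 h
- north: temperature 110 °C
- west: temperature 85 °C
- east: temperature 135 °C

    starting material + reagent → uncatalysed product (k1 = 0.117 M⁻¹ h⁻¹, Ea1 = 107 kJ mol⁻¹)
    reagent + catalyst + intermediate → catalyst + target (k2 = 45.7 M⁻² h⁻¹, Ea2 = 40.0 kJ mol⁻¹)
    starting material + catalyst ⇌ catalyst + intermediate (K3 = 5.4, k3 = 93.9 M⁻¹ h⁻¹, Ea3 = 74.0 kJ mol⁻¹, ΔH3 = −42.0 kJ mol⁻¹)
    solid substrate ⇌ starting material, rate k4*(cs4 - [starting material]) while solid is left; crystals form when [starting material] > cs4 (cs4 = 0.94 M, k4 = 1.23 h⁻¹)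
    intermediate → side product (k5 = 0.564 h⁻¹, Ea5 = 119 kJ mol⁻¹)
    (constants at 110 °C)

- the best flask by amount of target, in percent of the solid substrate charged; "all alike" if 1.5 percentage points covers them all (north / west / east / all alike)
- amount of target at the end, in percent of the solid substrate charged, north
- amount of target at the end, in percent of the solid substrate charged, west
- amount of target at the end, in percent of the solid substrate charged, east

- as a solid, counted per litre of solution: solid substrate
- constants are those at 110 °C; use the activation energies and enthalpies for any other temperature
- at the start none of the solid substrate is in solution
- what has only dissolved of solid substrate counts as not reacted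

**Bench rule.** At the bench I would read the selectivity at the charged reagent. Target forms at 45.7 M⁻² h⁻¹ × [catalyst][reagent][intermediate] and side product at 0.564 h⁻¹ × [intermediate]. Dividing one rate by the other removes both time and [intermediate], leaving d[side product]/d[target] = λ/[reagent]. Here λ = 0.0823 M, the loss concentration: the [reagent] at which, at 110 °C and the charged [catalyst], the intermediate divides evenly between target and side product. [reagent]/λ is the selectivity factor. Catalyst appears on both sides of its steps, so I held [catalyst] at its charge. For north, the rule gave side product at 4.11% of the target formed.

**Its border.** That rule needs a nearly constant [reagent], but complete conversion to target uses half of the reagent charge. I therefore let each target consume one reagent and integrated, which gave [side product] = λ ln(charged [reagent]/final [reagent]). Taking the final [reagent] as the charge minus the solid substrate, I got 5.70% side product in north, and so 94.3% target before any uncatalysed product.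

**Other temperatures.** Since the activation energy of the loss exceeds that of the catalysed step, λ rises with temperature. It came to 0.0146 M in west and 0.376 M in east. The same first pass gave 1.01% side product in west and 26.0% in east. The east figure took one reagent for each solid substrate, yet the step to side product takes none, so I held it as a first pass. Time has dropped out of this reckoning, so it could not tell me how far west had come by the end.

**The forecast.** The forecast named north as best, with 93.3% there, 88.5% in west and 77% in east. For west it judged that “conversion is slow”. Its north figure lies below my 94.3%, which counts no uncatalysed product.

**The result.** The simulation gave north as best, with 93.2% in north, 89.5% in west and 77.0% in east.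

**Flask north.** By 1.00 h in north the solid substrate stood at 0%, with 79.5% target and 4.19% side product formed. The 5.27% starting material and 9.54% intermediate then in solution ran on through the same steps, until 0.0288% intermediate stood at 2.00 h. North's reagent ended at 53% of its charge, so λ gives 5.28% side product, and the flask held 5.20%. The neighbour, north with 1.2 M reagent, ended at 27% of its reagent charge, so λ gives 10.7%, and that flask held 10.6% side product.

The rate constants were drawn at random within sensible limits; the run is a simulation.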